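The target is the depsidone with one labile stereocentre, the (S)-configured lactol carbon of its 3-hydroxyphthalide. The route below is a proposal on paper; no step has been run.

**Strategy.** The seven-membered depsidone ring is closed across ring A by making, in one base-mediated cascade, the aryl ether bond from the ring B oxygen to ring A C2 and the bond from the ester carbonyl carbon to the neighbouring ring A C1. Ring A enters non-aromatic, as 2-chloro-4-methyl-6-oxocyclohex-1-enecarbaldehyde (orcinol at the cyclohexane-1,3-dione level); ring B is a phenol whose future ester oxygen and adjacent CH2OH oxygen are tied in a six-membered cyclic carbonate that supplies the carbonyl carbon. Phenoxide addition–elimination, then vinylogous Dieckmann acylation, exploits the 1,3-dioxygenation of ring A and the ester-O/CH2OH pair of ring B. Aromatisation, aldehyde reduction, auxiliary-based setting of the lactol carbon and hydrogenolysis finish.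

Key step: step 10

Remark on the chemistry: the lactol carbon of a 3-hydroxyphthalide can epimerise through its ring-opened formyl acid, so it is set on a configurationally stable acetal and unveiled in the last step under neutral, aprotic conditions.

Lettering in names: ring A is the methyl-bearing ring (C1 ester carbonyl, C2 ether oxygen, C3 CH2OH, C4 OH, C6 CH3). Ring B is numbered as a phthalide (C3 lactol carbon, C4 ether oxygen, C5 ester oxygen, C6 CH2OH, C7 OH).

Step 1
Reactants: 1 2,6-dihydroxybenzaldehyde
Product: 2 2-(benzyloxy)-6-hydroxybenzaldehyde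
Conditions: BnBr (1.0 equiv), K2CO3 (1.0 equiv), DMF, rt
Reagents that add atoms: benzyl bromide BrCc1ccccc1
Why: Williamson etherification of a symmetrical resorcinol should stop at the mono-ether, because the remaining hydroxyl is hydrogen-bonded to the aldehyde and only one equivalent of base and halide is offered.

Step 2
Reactants: 2 2-(benzyloxy)-6-hydroxybenzaldehyde
Product: 3 2-(benzyloxy)-3-bromo-6-hydroxybenzaldehyde
Conditions: NBS (1.0 equiv), MeCN, 0 °C
Reagents that add atoms: N-bromosuccinimide O=C1CCC(=O)N1Br
Why: Electrophilic aromatic bromination should go para to the free phenol, the strongest donor, at the carbon that is also ortho to the benzyloxy group and meta to the aldehyde.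

Step 3
Reactants: 3 2-(benzyloxy)-3-bromo-6-hydroxybenzaldehyde
Product: 4 methyl 2-(benzyloxy)-3-formyl-4-hydroxybenzoate
Conditions: CO (1 atm), Pd(OAc)2, Xantphos, Et3N, MeOH/DMF, 70 °C
Reagents that add atoms: carbon monoxide [C-]#[O+]; methanol CO
Why: Palladium-catalysed methoxycarbonylation of the aryl bromide should tolerate the free phenol and the aldehyde.

Step 4
Reactants: 4 methyl 2-(benzyloxy)-3-formyl-4-hydroxybenzoate
Product: 5 methyl 2-(benzyloxy)-4-hydroxy-3-(hydroxymethyl)benzoate
Conditions: NaBH4, MeOH, 0 °C
Reagents that add atoms: none
Why: Borohydride reduction should convert the aryl aldehyde to the benzylic alcohol while the methyl ester stays untouched at 0 °C.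

Step 5
Reactants: 5 methyl 2-(benzyloxy)-4-hydroxy-3-(hydroxymethyl)benzoate
Product: 6 methyl 5-(benzyloxy)-2-oxo-4H-1,3-benzodioxine-6-carboxylate
Conditions: 1,1'-carbonyldiimidazole, CH2Cl2, rt
Reagents that add atoms: 1,1'-carbonyldiimidazole O=C(n1ccnc1)n1ccnc1
Why: Carbonylation of the 2-hydroxybenzyl alcohol unit should close the six-membered aryl alkyl carbonate, the only cyclic carbonate this phenol/alcohol pair can form.

Step 6
Reactants: 6 methyl 5-(benzyloxy)-2-oxo-4H-1,3-benzodioxine-6-carboxylate
Product: 7 methyl 5-(benzyloxy)-8-formyl-2-oxo-4H-1,3-benzodioxine-6-carboxylate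
Conditions: Cl2CHOMe, AgOSO2CF3 (2 equiv), CH2Cl2, −78 → 0 °C; aq. NaHCO3
Reagents that add atoms: dichloromethyl methyl ether COC(Cl)Cl; water O
Why: Rieche formylation (Friedel–Crafts attack of the chloro(methoxy)methyl cation) should occur para to the benzyloxy group at C8, the only free position that is not ortho to the deactivating ester.

Step 7
Reactants: 7 methyl 5-(benzyloxy)-8-formyl-2-oxo-4H-1,3-benzodioxine-6-carboxylate
Product: 9 methyl 5-(benzyloxy)-8-hydroxy-2-oxo-4H-1,3-benzodioxine-6-carboxylate, via aryl formate 8 (not isolated)
Conditions: mCPBA, CH2Cl2, rt; then MeOH, Et3N (cat.), 0 °C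
Reagents that add atoms: 3-chloroperoxybenzoic acid OOC(=O)c1cccc(Cl)c1
Why: In this Baeyer–Villiger (Dakin-type) oxidation the electron-rich aryl group migrates to give the formate, whose methanolysis should be far faster than that of the cyclic carbonate and free the phenol.

Step 8
Reactants: 9 methyl 5-(benzyloxy)-8-hydroxy-2-oxo-4H-1,3-benzodioxine-6-carboxylate
Product: 11 (±)-7-(benzyloxy)-4-hydroxy-3-methoxyphthalide bearing the six-membered cyclic carbonate O–C(=O)–O–CH2 from the C5 oxygen to the C6 methylene, via salicylaldehyde 10 (not isolated)
Conditions: hexamethylenetetramine, CF3CO2H, 75 °C; then 2 M HCl, rt; then MeOH, TsOH (cat.), 50 °C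
Reagents that add atoms: hexamethylenetetramine C1N2CN3CN1CN(C2)C3; water O; methanol CO
Why: Duff formylation ortho to the free phenol at the only unsubstituted ring carbon, followed by acid-catalysed ring–chain isomerisation of the methyl 2-formylbenzoate to its 3-methoxyphthalide pseudo-ester, should mask the aldehyde, the acetal carbon being racemic at this stage.

Step 9
Reactants: 12 5-methylcyclohexane-1,3-dione
Product: 13 (±)-2-chloro-4-methyl-6-oxocyclohex-1-ene-1-carbaldehyde
Conditions: POCl3 (2 equiv), DMF, CH2Cl2, 0 °C → rt; aq. NaOAc
Reagents that add atoms: N,N-dimethylformamide CN(C)C=O; phosphoryl chloride O=P(Cl)(Cl)Cl; water O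
Why: Vilsmeier–Haack–Arnold haloformylation of a cyclohexane-1,3-dione should formylate C2 and turn one enol hydroxyl into the vinyl chloride, the limited amount of reagent stopping it at the monochloride.

Step 10
Reactants: 11 (±)-ring B phenol with cyclic carbonate and 3-methoxyphthalide; 13 (±)-2-chloro-4-methyl-6-oxocyclohex-1-ene-1-carbaldehyde
Product: 15 dihydro-depsidone (mixture of diastereomers and tautomers, keto form drawn): ring A is a 3-formyl-6-methyl-4-oxocyclohex-2-ene whose C1–H carbon is bonded to the ester carbonyl and whose C2 is bonded to the ether oxygen; ring B carries free C6–CH2OH, C7–OBn and the 3-methoxyphthalide, via vinylogous ester 14 (not isolated)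
Conditions: Cs2CO3 (3 equiv), MeCN (0.05 M), 0 °C → 45 °C; AcOH quench
Reagents that add atoms: none
Why: The caesium phenoxide of 11 adds to the β-carbon of the chlorovinyl aldehyde 13 and expels chloride (addition–elimination) to give vinylogous ester 14, whose ring CH2 beside the aryloxy carbon, vinylogously acidified by both the ketone and the aldehyde, is deprotonated and attacks the carbonate carbonyl; the benzylic alkoxide leaves, the aryl ester remains and the product rests as a stabilised enolate. The closest known reaction types are the O-vinylation of phenoxides by β-chlorovinyl carbonyl compounds and the intramolecular Claisen (Dieckmann-type) C-acylation of an enolate by an aryl alkyl carbonate, as in the 4-hydroxycoumarin synthesis from 2-hydroxyacetophenone and diethyl carbonate. The seven-membered 1,4-dioxepin-5-one ring closes by 7-exo-trig attack of the carbanion on the carbonate C=O while the six-membered carbonate ring opens. The new CH centre on ring A is formed without control and, like the CH–CH3 centre, disappears on aromatisation in step 11. Regioselectivity on ring A is secured by the symmetry of the parent dione: whichever carbonyl carbon carries the aryloxy group, the neighbouring CH2 is the only carbanion that can reach the carbonate and it lies next to the CH–CH3 carbon, whereas acylation at the formyl-bearing carbon would give a non-enolisable adduct that reverts. Regioselectivity on ring B is secured by the carbonate itself, which fixes the carbonyl carbon on the C5 oxygen and leaves the C4 phenoxide as the only oxygen nucleophile, since transfer of the carbonate to that oxygen would require a strained five-membered catechol carbonate and a free alkoxide.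

Step 11
Reactants: 15 dihydro-depsidone (mixture of diastereomers)
Product: 16 depsidone aldehyde, racemic at the acetal carbon: ring A 3-formyl-4-hydroxy-6-methyl; ring B 6-CH2OH, 7-OBn, 3-methoxyphthalide
Conditions: DDQ (1.1 equiv), 1,4-dioxane, rt
Reagents that add atoms: none
Why: Quinone dehydrogenation of the enolised cyclohexenone (hydride abstraction at the CH–CH3 carbon, then proton loss and tautomerisation) should aromatise ring A to the 3-formyl-4-hydroxy arene and erase its two stereocentres.

Step 12
Reactants: 16 depsidone aldehyde
Product: 17 depsidone diol, racemic at the acetal carbon: as 16 with ring A C3–CH2OH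
Conditions: NaBH4, THF/EtOH, −20 °C; AcOH quench
Reagents that add atoms: none
Why: Borohydride reduction at low temperature should take the aryl aldehyde, which is more electrophilic than the aryl ester, the lactone and the pseudo-ester acetal.

Step 13
Reactants: 17 depsidone diol (racemic methyl pseudo-ester); 18 (S)-1-phenylethanol
Product: 19 depsidone with (3S)-3-[(1S)-1-phenylethoxy]phthalide acetal, otherwise as 17
Conditions: 18 (5 equiv), camphorsulfonic acid (10 mol%), CH2Cl2, 5 Å molecular sieves, rt; chromatographic separation, the (3R) epimer resubmitted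
Reagents that add atoms: none
Why: Acid-catalysed transacetalisation through the phthalidyl oxocarbenium ion forms both acetal epimers reversibly, and because the alcohol is enantiopure they are diastereomers, so the (3S) epimer can be isolated and the (3R) epimer returned to the equilibration (auxiliary-based resolution with recycling).

Step 14
Reactants: 19 (3S)-acetal depsidone
Product: 20 target: (S)-lactol depsidone (3-hydroxyphthalide; ring A 4-OH, 3-CH2OH, 6-CH3; ring B 6-CH2OH, 7-OH)
Conditions: H2 (1 atm), 10% Pd/C, EtOAc, rt; filtration and evaporation in the cold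
Reagents that add atoms: none
Why: Hydrogenolysis should cleave the benzyl ether and the 1-phenylethyl acetal ether at their PhC–O bonds, so the bond between oxygen and the acetal carbon is not broken and the lactol is released with retention under neutral, aprotic conditions.

**Compound list**

1 | 2,6-dihydroxybenzaldehyde | O=Cc1c(O)cccc1O | starting material
2 | 2-(benzyloxy)-6-hydroxybenzaldehyde | O=Cc1c(O)cccc1OCc1ccccc1 | intermediate
3 | 2-(benzyloxy)-3-bromo-6-hydroxybenzaldehyde | O=Cc1c(O)ccc(Br)c1OCc1ccccc1 | intermediate
4 | methyl 2-(benzyloxy)-3-formyl-4-hydroxybenzoate | COC(=O)c1ccc(O)c(C=O)c1OCc1ccccc1 | intermediate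
5 | methyl 2-(benzyloxy)-4-hydroxy-3-(hydroxymethyl)benzoate | COC(=O)c1ccc(O)c(CO)c1OCc1ccccc1 | intermediate
6 | methyl 5-(benzyloxy)-2-oxo-4H-1,3-benzodioxine-6-carboxylate | COC(=O)c1ccc2OC(=O)OCc2c1OCc1ccccc1 | intermediate
7 | methyl 5-(benzyloxy)-8-formyl-2-oxo-4H-1,3-benzodioxine-6-carboxylate | COC(=O)c1cc(C=O)c2OC(=O)OCc2c1OCc1ccccc1 | intermediate
8 | methyl 5-(benzyloxy)-8-(formyloxy)-2-oxo-4H-1,3-benzodioxine-6-carboxylate (aryl formate) | COC(=O)c1cc(OC=O)c2OC(=O)OCc2c1OCc1ccccc1 | intermediate (not isolated)
9 | methyl 5-(benzyloxy)-8-hydroxy-2-oxo-4H-1,3-benzodioxine-6-carboxylate | COC(=O)c1cc(O)c2OC(=O)OCc2c1OCc1ccccc1 | intermediate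
10 | methyl 5-(benzyloxy)-7-formyl-8-hydroxy-2-oxo-4H-1,3-benzodioxine-6-carboxylate (salicylaldehyde) | COC(=O)c1c(C=O)c(O)c2OC(=O)OCc2c1OCc1ccccc1 | intermediate (not isolated)
11 | (±)-7-(benzyloxy)-4-hydroxy-3-methoxyphthalide with the six-membered cyclic carbonate O–C(=O)–O–CH2 from the C5 oxygen to the C6 methylene | COC1OC(=O)c2c(OCc3ccccc3)c3COC(=O)Oc3c(O)c12 | intermediate
12 | 5-methylcyclohexane-1,3-dione | CC1CC(=O)CC(=O)C1 | starting material
13 | (±)-2-chloro-4-methyl-6-oxocyclohex-1-ene-1-carbaldehyde | O=CC1=C(Cl)CC(C)CC1=O | intermediate
14 | aryl vinylogous ester: 11 bonded through its C4 oxygen to C2 of 4-methyl-6-oxocyclohex-1-ene-1-carbaldehyde (mixture of diastereomers) | COC1OC(=O)c2c(OCc3ccccc3)c3COC(=O)Oc3c(OC3=C(C=O)C(=O)CC(C)C3)c12 | intermediate (not isolated)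
15 | dihydro-depsidone, keto tautomer drawn (mixture of diastereomers): seven-membered ring closed, ring A 3-formyl-6-methyl-4-oxocyclohex-2-ene, ring B with free CH2OH, OBn and 3-methoxyphthalide | CC1CC(=O)C(C=O)=C2Oc3c(c(CO)c(OCc4ccccc4)c4C(=O)OC(OC)c34)OC(=O)C12 | intermediate
16 | depsidone aldehyde, racemic at the acetal carbon: ring A 3-CHO, 4-OH, 6-CH3; ring B 6-CH2OH, 7-OBn, 3-methoxyphthalide | Cc1cc(O)c(C=O)c2Oc3c(c(CO)c(OCc4ccccc4)c4C(=O)OC(OC)c34)OC(=O)c12 | intermediate
17 | depsidone diol, racemic at the acetal carbon: as 16 with ring A 3-CH2OH | Cc1cc(O)c(CO)c2Oc3c(c(CO)c(OCc4ccccc4)c4C(=O)OC(OC)c34)OC(=O)c12 | intermediate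
18 | (S)-1-phenylethanol | C[C@H](O)c1ccccc1 | starting material
19 | depsidone with (3S)-3-[(1S)-1-phenylethoxy]phthalide acetal and 7-OBn | Cc1cc(O)c(CO)c2Oc3c(c(CO)c(OCc4ccccc4)c4C(=O)O[C@H](O[C@@H](C)c5ccccc5)c34)OC(=O)c12 | intermediate
20 | target, (S)-configured 3-hydroxyphthalide depsidone (consalazinic acid constitution) | Cc1cc(O)c(CO)c2c1C(=O)Oc1c(CO)c(O)c3c(c1O2)[C@@H](O)OC3=O | target

**Step count.** Total: 14 steps. Longest linear sequence: 13 steps (steps 1–8 and 10–14); step 9 is the one-step side branch.

**The three steps most likely to fail**

Step 10. Deprotonation of the ring CH2 of the vinylogous ester by carbonate base may be too slow, so that the cascade stops after ether formation and the reactive aryl vinylogous ester is consumed by hydrolysis or intermolecular acyl transfer. The fallback separates the two bond formations and replaces the enolate acylation by an electrophilic aromatic acylation. It sets out from 11 and 13, which with K2CO3 in acetone at 0 °C should give the vinylogous ester 14, now isolated. DDQ in dioxane should aromatise its cyclohexenone ring to the diaryl ether with a 2-aryloxy-6-hydroxy-4-methylbenzaldehyde ring A and the intact carbonate, F1. Treatment of F1 with Sc(OSO2CF3)3 (cat.) in 1,2-dichloroethane at 60 °C should let the ring A carbon para to the phenol and ortho to the aryloxy group attack the carbonate carbonyl (Fries-type intramolecular Friedel–Crafts acylation, with opening of the carbonate). This comes back to the route at 16.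

Step 8. Electrophilic substitution at the crowded carbon between the phenol and the ester may stall, and hot trifluoroacetic acid may cleave the benzyl ether next to the ester. The fallback puts a halogen at that carbon and turns it into the formyl group by catalysis. It sets out from 9, which with NBS in MeCN at 0 °C should give methyl 5-(benzyloxy)-7-bromo-8-hydroxy-2-oxo-4H-1,3-benzodioxine-6-carboxylate, F2. Palladium-catalysed reductive carbonylation of F2 (CO/H2, Pd(OAc)2, di(1-adamantyl)-n-butylphosphine, TMEDA, toluene, 100 °C) should give the salicylaldehyde 10. Isomerisation of 10 with MeOH and TsOH, as in the second half of step 8, comes back to the route at 11.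

Step 14. The two ArCH2–OH bonds may be hydrogenolysed to methyl groups, and slow cleavage of the hindered benzyl ether may prolong the exposure of the free lactol and allow epimerisation. The fallback unveils the lactol without hydrogen. It sets out from 17, whose benzyl ether, ortho to the lactone carbonyl, should be cleaved by chelation with MgBr2·OEt2 (benzene/Et2O, 40 °C) to give the 7-hydroxy methyl pseudo-ester, F3. Transacetalisation of F3 with (S)-1-(2-nitrophenyl)ethanol (camphorsulfonic acid, CH2Cl2, 5 Å molecular sieves) and separation as in step 13 should give the (3S)-3-[(1S)-1-(2-nitrophenyl)ethoxy] acetal, F4. Irradiation of F4 at 365 nm in MeCN at 0 °C should cleave the nitrobenzylic C–O bond and release the lactol with retention, which comes back to the route at 20.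

Further compounds
F1 | step 10 | diaryl ether: 11 bonded through its C4 oxygen to C2 of 6-hydroxy-4-methylbenzaldehyde (aromatic ring A, carbonate intact) | COC1OC(=O)c2c(OCc3ccccc3)c3COC(=O)Oc3c(Oc3cc(C)cc(O)c3C=O)c12
F2 | step 8 | methyl 5-(benzyloxy)-7-bromo-8-hydroxy-2-oxo-4H-1,3-benzodioxine-6-carboxylate | COC(=O)c1c(Br)c(O)c2OC(=O)OCc2c1OCc1ccccc1
F3 | step 14 | depsidone triol, racemic methyl pseudo-ester: as 17 with ring B 7-OH | Cc1cc(O)c(CO)c2Oc3c(c(CO)c(O)c4C(=O)OC(OC)c34)OC(=O)c12
F4 | step 14 | depsidone with (3S)-3-[(1S)-1-(2-nitrophenyl)ethoxy]phthalide acetal and ring B 7-OH | Cc1cc(O)c(CO)c2Oc3c(c(CO)c(O)c4C(=O)O[C@H](O[C@@H](C)c5ccccc5[N+](=O)[O-])c34)OC(=O)c12
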